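I read both new flasks at 120 min, so the question was how many lifetimes of Sbt fit into that time.

| flask | Sbt | Rea | remark | time |
|---|---|---|---|---|
| zeta | 0.10 M | 0.55 M | run made earlier |  |
| eta | 0.10 M | 1.1 M | run made earlier |  |
| Sunday's | 0.10 M | 0.800 M |  | 2.0 h |
| Friday's | 0.10 M | 0.400 M |  | 2.0 h |

| run | time / min | Sbt.Rea / % | Sbt / % |
|---|---|---|---|
| zeta | 6.00 | 76 | 24 |
| zeta | 15.0 | 99 | 2 |
| zeta | 30.0 | 96 | 1 |
| zeta | 50.0 | 94 | 0 |
| zeta | 60.0 | 98 | 0 |
| zeta | 80.0 | 100 | 2 |
| eta | 6.00 | 95 | 6 |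
| eta | 12.0 | 98 | 2 |
| eta | 20.0 | 100 | 2 |
| eta | 30.0 | 98 | 3 |
| eta | 50.0 | 98 | 0 |
| eta | 80.0 | 97 | 0 |

(readings scatter by 1.5 percentage points)

- a reading or a percentage of Sbt.Rea counts all its forms, free or not

* which of the two there is more of at the end, Sunday's (Sbt.Rea / Sid)
* which of the two there is more of at the end, Friday's (Sbt.Rea / Sid)
* Sbt.Rea at the end, in percent of the Sbt charged, Sunday's
* Sbt.Rea at the end, in percent of the Sbt charged, Friday's

I took the rate as k[Sbt][Rea], with k the second-order constant and Rea taken as charged. Zeta's 24 % of Sbt at 6.00 min read as k = 0.432 M⁻¹ min⁻¹, and eta's 6 % at 6.00 min read as 0.426 M⁻¹ min⁻¹. I carried their mean, 0.429 M⁻¹ min⁻¹, where the forecast reckoned about 0.45.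

From that I reckoned the turnover count N, the product of k, the charged Rea and the time: the number of Sbt lifetimes that fit into the run. It came to 20.6 for Friday's and 41.2 for Sunday's.

The first rung is the lifetime itself, 2.91 min in Sunday's and 5.82 min in Friday's. On this rung Sbt falls and Sbt.Rea rises. Sbt is the limiting reagent, so Friday's Rea could fall to 75.0 % of its charge, and the pseudo-first-order picture holds only roughly there.

The next rung is the plateau. From the second reading on, the earlier runs averaged 97.8 % Sbt.Rea, with a scatter of 1.5 percentage points on each reading and no drift I could see up to 80.0 min.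

The top rung is the run, 120 min, much longer than either lifetime. So I expected both flasks to be read on the plateau, though 120 min lies past the last reading at 80.0 min.

The forecast gave Sbt.Rea the larger amount in both flasks, at 98 % (93 % to 100 %) for Sunday's and 97 % (92 % to 100 %) for Friday's: “Two hours is ample for both.”

Sunday's gave 97.9 % Sbt.Rea and Friday's 97.9 %, against 2.12 % and 2.12 % of Sid, so the forecast held. Friday's figure includes 1.88 % as Spx, crystals of Sbt.Rea. To move Sunday's answer by 6 points, its Rea had to come down to 0.123 M, a count of 6.34, which is below Friday's 20.6.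

    Sbt + Rea → Sbt.Rea (k = 0.00799 M⁻¹ s⁻¹)
    Sbt + Rea → Sid (k = 1.73 × 10⁻⁴ M⁻¹ s⁻¹)
    Spx ⇌ Sbt.Rea, rate k3*(cs3 - [Sbt.Rea]) while solid is left; crystals form when [Sbt.Rea] > cs3 (solubility = 0.0960 M, k = 0.00138 s⁻¹)

A neighbour of Friday's flask had 0.10 M of Rea, which is 1.00 equiv. Its count is 5.15, and since Rea falls together with Sbt at equal charges, my rate k[Sbt][Rea] leaves a share 1/(1+N), or 16.3 % of Sbt. The flask gave 14.5 % of Sbt and 83.6 % of Sbt.Rea.

The numbers in the tables were generated by integration on assumed constants; scatter was added.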